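## Retrosynthetic overview

1. 15-Deoxybudlein A ⇐ angeloylation of the free C8 alcohol of the macrocycle (last step).
2. Ten-membered carbocycle and trans-fused α-methylene-γ-lactone ⇐ one intramolecular Cr(II) Barbier allylation (C6–C7) of a Z-enal onto a 2-(bromomethyl)enoate, then lactonization (these two rings form together, last).
3. 3(2H)-Furanone with the C10 quaternary centre ⇐ Au(III)-catalysed heterocyclization/1,2-methyl shift of an acyclic 2-hydroxy-2-alkynyl ketone (first ring; the carbinol configuration is transferred to C10).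
4. That ketone ⇐ catalyst-controlled Mukaiyama aldol (C8–C9, sets C8) of a methyl ketone with a C5 bromo-enal made by Morita–Baylis–Hillman reaction and allylic transposition.
5. Methyl ketone ⇐ new catalytic enantioselective alkynylation of biacetyl with (Z)-3-methylpent-2-en-4-yn-1-ol (C1–C2 bond, sets the carbinol).

Assumption: the absolute sense of induction of the chiral catalysts in steps 3 and 5 is not certain on these substrates; step 3 is written for the ligand antipode that gives (R)-8, while in step 5 the antipode named is the one taken to give the configuration drawn, and the other antipode is used if it does not (locants C1–C15 follow germacranolide numbering).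

## Route

Step 1
Reactants: 1 2,2-dimethoxyacetaldehyde; 2 methyl acrylate
Product: 3 methyl 3-hydroxy-4,4-dimethoxy-2-methylidenebutanoate (racemic)
Conditions: DABCO (0.5 equiv), dioxane/H2O 1:1, 23 °C
Reagents that add atoms: none
Why: Morita–Baylis–Hillman reaction of an activated, non-enolizable aldehyde; the carbinol centre is racemic and is erased in step 2.

Step 2
Reactants: 3 MBH adduct
Product: 5 methyl (2Z)-2-(bromomethyl)-4-oxobut-2-enoate, via acetal bromide 4 (not isolated)
Conditions: 48% aq HBr, H2SO4 (cat.), CH2Cl2, 0 → 23 °C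
Reagents that add atoms: hydrogen bromide, Br; water, O
Why: SN2′ displacement of the protonated MBH alcohol by bromide (allylic transposition of MBH adducts) gives the more stable Z-bromide with the C4 substituent trans to the ester, and the aqueous acid hydrolyses the dimethyl acetal in the same flask.

Step 3
Reactants: 6 (2Z)-3-methylpent-2-en-4-yn-1-ol; 7 butane-2,3-dione (biacetyl)
Product: 8 (3R,6Z)-3,8-dihydroxy-3,6-dimethyloct-6-en-4-yn-2-one
Conditions: Zn(OTf)2 (20 mol %), threo-3-(TBSO)-2-(dimethylamino)-1-(4-nitrophenyl)propan-1-ol (22 mol %, antipode chosen for the 3R configuration of 8), Et3N (40 mol %), 7 (3 equiv), toluene, 23 °C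
Reagents that add atoms: none
Why: Proposed new method: catalytic enantioselective mono-alkynylation of an enolizable dialkyl 1,2-diketone – Zn(OTf)2/Et3N turns the terminal alkyne of 6 into a zinc acetylide in situ, biacetyl binds s-cis through both carbonyl oxygens to the chiral zinc amino-alkoxide (two-point chelation, as an α-ketoester does) and the acetylide is delivered to one carbonyl face, creating the C3 carbinol (R; it becomes C10 of the target); biacetyl is C2-symmetric so only face selectivity matters, excess diketone and the hindered, less electrophilic α-ketol product suppress bis-addition, and the free primary OH is carried as its zinc alkoxide; closest known reaction type: Zn(II)/amino-alcohol-catalysed asymmetric alkynylation of α-ketoesters and aldehydes (Carreira-type alkynylation).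

Step 4
Reactants: 8 α-hydroxy methyl ketone
Product: 9 (3R,6Z)-3,6-dimethyl-2,3,8-tris[(trimethylsilyl)oxy]octa-1,6-dien-4-yne
Conditions: TMSOTf (3.5 equiv), Et3N (5 equiv), CH2Cl2, 0 °C
Reagents that add atoms: trimethylsilyl trifluoromethanesulfonate, C[Si](C)(C)OS(=O)(=O)C(F)(F)F
Why: Soft enolization/silylation; only the acetyl CH3 can enolize (the other α-carbon is quaternary), both hydroxyls are capped and the stereocentre is untouched.

Step 5
Reactants: 9 tris-TMS enol silane; 5 bromo-enal
Product: 11 methyl (2Z,4R,7R,10Z)-2-(bromomethyl)-4,7,12-trihydroxy-7,10-dimethyl-6-oxododeca-2,10-dien-8-ynoate, via trichlorosilyl aldolate 10 (not isolated)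
Conditions: SiCl4 (1.5 equiv), (R,R)-binaphthyldiamine bisphosphoramide (5 mol %), i-Pr2NEt (10 mol %), CH2Cl2, −78 °C; aq NaHCO3; then aq citric acid, THF, 0 °C
Reagents that add atoms: silicon tetrachloride, Cl[Si](Cl)(Cl)Cl (its SiCl3 group is held in 10 only)
Why: Lewis-base-activated SiCl4 Mukaiyama aldol (Denmark type), well suited to methyl-ketone enol silanes and conjugated aldehydes: the chiral phosphoramide-bound silyl cation activates the enal and exposes its Re face, setting C4 (R; C8 of the target) under catalyst control, and aqueous acid then frees the three hydroxyls.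

Step 6
Reactants: 11 triol
Product: 12 methyl (2Z,4R,7R,10Z)-2-(bromomethyl)-7-hydroxy-7,10-dimethyl-6-oxo-4,12-bis[(triethylsilyl)oxy]dodeca-2,10-dien-8-ynoate
Conditions: TESOTf (2.1 equiv), 2,6-lutidine (3 equiv), CH2Cl2, −78 °C
Reagents that add atoms: triethylsilyl trifluoromethanesulfonate, CC[Si](CC)(CC)OS(=O)(=O)C(F)(F)F
Why: Silylation of the primary and secondary hydroxyls while the hindered tertiary α-keto carbinol stays free for step 7; the non-nucleophilic base spares the allylic bromide and stops 5-exo O-alkylation of the C4 hydroxyl by the CH2Br group.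

Step 7
Reactants: 12 bis-TES 2-hydroxy-2-alkynyl ketone
Product: 13 methyl (2Z,4R)-2-(bromomethyl)-5-{(2R)-2-methyl-3-oxo-5-[(2Z)-4-[(triethylsilyl)oxy]but-2-en-2-yl]-2,3-dihydrofuran-2-yl}-4-[(triethylsilyl)oxy]pent-2-enoate
Conditions: AuCl3 (5 mol %), CH2Cl2, 23 °C
Reagents that add atoms: none
Why: Gold-catalysed heterocyclization/1,2-migration domino of 2-hydroxy-2-alkynyl ketones to 3(2H)-furanones: the ketone oxygen adds 5-endo to the activated alkyne, the methyl group then shifts suprafacially from the carbinol carbon to the oxocarbenium carbon (α-ketol-type 1,2-shift) so that the (R) carbinol is translated into the (R) quaternary C2 of the furanone (C10 of the target), and protodeauration releases the catalyst.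

Step 8
Reactants: 13 furanone bis-TES ether
Product: 14 methyl (2Z,4R)-2-(bromomethyl)-5-{(2R)-2-methyl-3-oxo-5-[(2Z)-4-oxobut-2-en-2-yl]-2,3-dihydrofuran-2-yl}-4-[(triethylsilyl)oxy]pent-2-enoate
Conditions: (COCl)2, DMSO, CH2Cl2, −78 → −40 °C; i-Pr2NEt, −78 → 0 °C
Reagents that add atoms: none
Why: Swern oxidation applied directly to a primary triethylsilyl ether (primary TES ethers are oxidized, the secondary one is not), giving the Z-enal without a separate deprotection; Hünig's base at low temperature avoids Z→E isomerization and quaternization of the allylic bromide.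

Step 9
Reactants: 14 Z-enal allylic bromide
Product: 16 (6R,7R,8R,10R)-8-hydroxy-1-oxo-3,10-epoxygermacra-2,4Z,11(13)-trien-12,6-olide, via TES-protected macrolactone 15 (not isolated)
Conditions: CrCl2 (10 equiv), THF, 5 mM, slow addition, 23 °C; then 1 M HCl, 23 °C
Reagents that add atoms: none
Why: Intramolecular Nozaki–Hiyama-type Barbier allylation, the usual ring closure for germacranolide lactones: the allylchromium(III) adds through its γ-carbon (C7) to the enal in a chair transition state in which the tether holds C5 and C8 antiperiplanar across the new C6–C7 bond, giving the 6,7-trans arrangement (6R,7R) relative to the fixed 8R and 10R centres; the chromium alkoxide closes the γ-lactone on the methyl ester and HCl removes the TES group.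

Step 10
Reactants: 16 C8 alcohol; 17 angelic acid [(2Z)-2-methylbut-2-enoic acid]
Product: 19 15-deoxybudlein A, via angelic 2,4,6-trichlorobenzoic mixed anhydride 18 (not isolated)
Conditions: 17, 2,4,6-Cl3C6H2COCl, Et3N, toluene, 23 °C; then 16, 80 °C
Reagents that add atoms: 2,4,6-trichlorobenzoyl chloride, O=C(Cl)c1c(Cl)cc(Cl)cc1Cl (its acyl group is held in 18 only)
Why: Yamaguchi-type mixed-anhydride esterification run without DMAP, the standard way to make angelates without Z→E isomerization to the tiglate; the C8 hydroxyl is the only one present and no stereocentre is touched.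

## Compound list

1 | 2,2-dimethoxyacetaldehyde | COC(OC)C=O | starting material
2 | methyl acrylate | C=CC(=O)OC | starting material
3 | methyl 3-hydroxy-4,4-dimethoxy-2-methylidenebutanoate (racemic) | C=C(C(=O)OC)C(O)C(OC)OC | intermediate
4 | methyl (2Z)-2-(bromomethyl)-4,4-dimethoxybut-2-enoate | COC(=O)/C(CBr)=C/C(OC)OC | intermediate (not isolated)
5 | methyl (2Z)-2-(bromomethyl)-4-oxobut-2-enoate | COC(=O)/C(CBr)=C/C=O | intermediate
6 | (2Z)-3-methylpent-2-en-4-yn-1-ol | C#C/C(C)=C\CO | starting material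
7 | butane-2,3-dione | CC(=O)C(C)=O | starting material
8 | (3R,6Z)-3,8-dihydroxy-3,6-dimethyloct-6-en-4-yn-2-one | CC(=O)[C@](C)(O)C#C/C(C)=C\CO | intermediate
9 | (3R,6Z)-3,6-dimethyl-2,3,8-tris[(trimethylsilyl)oxy]octa-1,6-dien-4-yne | C=C(O[Si](C)(C)C)[C@](C)(O[Si](C)(C)C)C#C/C(C)=C\CO[Si](C)(C)C | intermediate
10 | methyl (2Z,4R,7R,10Z)-2-(bromomethyl)-7,10-dimethyl-6-oxo-4-[(trichlorosilyl)oxy]-7,12-bis[(trimethylsilyl)oxy]dodeca-2,10-dien-8-ynoate | COC(=O)/C(CBr)=C/[C@H](O[Si](Cl)(Cl)Cl)CC(=O)[C@](C)(O[Si](C)(C)C)C#C/C(C)=C\CO[Si](C)(C)C | intermediate (not isolated)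
11 | methyl (2Z,4R,7R,10Z)-2-(bromomethyl)-4,7,12-trihydroxy-7,10-dimethyl-6-oxododeca-2,10-dien-8-ynoate | COC(=O)/C(CBr)=C/[C@H](O)CC(=O)[C@](C)(O)C#C/C(C)=C\CO | intermediate
12 | methyl (2Z,4R,7R,10Z)-2-(bromomethyl)-7-hydroxy-7,10-dimethyl-6-oxo-4,12-bis[(triethylsilyl)oxy]dodeca-2,10-dien-8-ynoate | COC(=O)/C(CBr)=C/[C@H](O[Si](CC)(CC)CC)CC(=O)[C@](C)(O)C#C/C(C)=C\CO[Si](CC)(CC)CC | intermediate
13 | methyl (2Z,4R)-2-(bromomethyl)-5-{(2R)-2-methyl-3-oxo-5-[(2Z)-4-[(triethylsilyl)oxy]but-2-en-2-yl]-2,3-dihydrofuran-2-yl}-4-[(triethylsilyl)oxy]pent-2-enoate | COC(=O)/C(CBr)=C/[C@H](O[Si](CC)(CC)CC)C[C@@]1(C)OC(/C(C)=C\CO[Si](CC)(CC)CC)=CC1=O | intermediate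
14 | methyl (2Z,4R)-2-(bromomethyl)-5-{(2R)-2-methyl-3-oxo-5-[(2Z)-4-oxobut-2-en-2-yl]-2,3-dihydrofuran-2-yl}-4-[(triethylsilyl)oxy]pent-2-enoate | COC(=O)/C(CBr)=C/[C@H](O[Si](CC)(CC)CC)C[C@@]1(C)OC(/C(C)=C\C=O)=CC1=O | intermediate
15 | 8-O-triethylsilyl ether of 16 (same configuration at C6, C7, C8 and C10) | C=C1C(=O)O[C@@H]2/C=C(/C)C3=CC(=O)[C@@](C)(C[C@@H](O[Si](CC)(CC)CC)[C@@H]12)O3 | intermediate (not isolated)
16 | (6R,7R,8R,10R)-8-hydroxy-1-oxo-3,10-epoxygermacra-2,4Z,11(13)-trien-12,6-olide | C=C1C(=O)O[C@@H]2/C=C(/C)C3=CC(=O)[C@@](C)(C[C@@H](O)[C@@H]12)O3 | intermediate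
17 | angelic acid, (2Z)-2-methylbut-2-enoic acid | C/C=C(/C)C(=O)O | starting material
18 | (2Z)-2-methylbut-2-enoic 2,4,6-trichlorobenzoic anhydride | C/C=C(/C)C(=O)OC(=O)c1c(Cl)cc(Cl)cc1Cl | intermediate (not isolated)
19 | 15-deoxybudlein A, (6R,7R,8R,10R) | C=C1C(=O)O[C@@H]2/C=C(/C)C3=CC(=O)[C@@](C)(C[C@@H](OC(=O)/C(C)=C\C)[C@@H]12)O3 | target

## Step count and risks

Total step count: 10. Longest linear sequence: 8 steps (steps 3–10, from 6 and 7); steps 1–2 are a two-step branch to 5.

The three steps most likely to fail: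

**Step 3 (new alkynylation).** Biacetyl may self-condense under amine base, or the enantioselectivity may be low. The fallback uses known chemistry only, sets out from 6 and comes back at 8. Compound 6 is added to methyl pyruvate with the Zn(OTf)2/(1S,2S)-3-(TBSO)-2-(dimethylamino)-1-(4-nitrophenyl)propan-1-ol/Et3N system, which is established for α-ketoesters, to give methyl (2R,5Z)-2,7-dihydroxy-2,5-dimethylhept-5-en-3-ynoate F1. MeNH(OMe)·HCl/i-PrMgCl converts the ester into the Weinreb amide (2R,5Z)-2,7-dihydroxy-N-methoxy-N,2,5-trimethylhept-5-en-3-ynamide F2. Excess MeMgBr then gives 8. This costs two extra steps.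

**Step 5 (asymmetric aldol).** Aldehyde 5 is a very reactive γ-oxo-enoate with an allylic bromide, the facial control has to override the adjacent quaternary carbinol, and triol 11 can cyclize to a 2,5-dihydrofuran if it is handled under basic conditions. The fallback sets out from 8 and comes back at 12. TESCl/imidazole silylates only the primary hydroxyl of 8 and gives (3R,6Z)-3-hydroxy-3,6-dimethyl-8-[(triethylsilyl)oxy]oct-6-en-4-yn-2-one F3. Enolization with Ipc2BCl (2.3 equiv, antipode chosen for Re-face attack)/Et3N and addition to 5 is a reagent-controlled boron aldol; the tertiary OH is tied up as its borinate and freed on work-up. It gives methyl (2Z,4R,7R,10Z)-2-(bromomethyl)-4,7-dihydroxy-7,10-dimethyl-6-oxo-12-[(triethylsilyl)oxy]dodeca-2,10-dien-8-ynoate F4, whose C4 epimers can be separated because C7 is already fixed. TESOTf/2,6-lutidine at −78 °C then silylates the secondary hydroxyl and delivers 12.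

**Step 9 (Barbier macrocyclization).** Oligomerization is possible, and the C6/C7 configuration rests on a transition-state argument, not on a certainty. The fallback sets out from 13 and comes back at 16. Pd-catalysed borylation of the allylic bromide of 13 (B2pin2, Pd2(dba)3, toluene) gives methyl (2E,4R)-5-{(2R)-2-methyl-3-oxo-5-[(2Z)-4-[(triethylsilyl)oxy]but-2-en-2-yl]-2,3-dihydrofuran-2-yl}-2-[(4,4,5,5-tetramethyl-1,3,2-dioxaborolan-2-yl)methyl]-4-[(triethylsilyl)oxy]pent-2-enoate F5 (same alkene geometry as 13; only the CIP letter changes). Swern oxidation of its primary TES ether gives methyl (2E,4R)-5-{(2R)-2-methyl-3-oxo-5-[(2Z)-4-oxobut-2-en-2-yl]-2,3-dihydrofuran-2-yl}-2-[(4,4,5,5-tetramethyl-1,3,2-dioxaborolan-2-yl)methyl]-4-[(triethylsilyl)oxy]pent-2-enoate F6. This isolable 2-(alkoxycarbonyl)allylboronate is closed at 5 mM by Sc(OTf)3-catalysed intramolecular allylboration through a closed six-membered transition state. 1 M HCl then lactonizes and removes the TES group to give 16.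

Further compounds
F1 | step 3 | methyl (2R,5Z)-2,7-dihydroxy-2,5-dimethylhept-5-en-3-ynoate | COC(=O)[C@](C)(O)C#C/C(C)=C\CO
F2 | step 3 | (2R,5Z)-2,7-dihydroxy-N-methoxy-N,2,5-trimethylhept-5-en-3-ynamide | CON(C)C(=O)[C@](C)(O)C#C/C(C)=C\CO
F3 | step 5 | (3R,6Z)-3-hydroxy-3,6-dimethyl-8-[(triethylsilyl)oxy]oct-6-en-4-yn-2-one | CC(=O)[C@](C)(O)C#C/C(C)=C\CO[Si](CC)(CC)CC
F4 | step 5 | methyl (2Z,4R,7R,10Z)-2-(bromomethyl)-4,7-dihydroxy-7,10-dimethyl-6-oxo-12-[(triethylsilyl)oxy]dodeca-2,10-dien-8-ynoate | COC(=O)/C(CBr)=C/[C@H](O)CC(=O)[C@](C)(O)C#C/C(C)=C\CO[Si](CC)(CC)CC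
F5 | step 9 | methyl (2E,4R)-5-{(2R)-2-methyl-3-oxo-5-[(2Z)-4-[(triethylsilyl)oxy]but-2-en-2-yl]-2,3-dihydrofuran-2-yl}-2-[(4,4,5,5-tetramethyl-1,3,2-dioxaborolan-2-yl)methyl]-4-[(triethylsilyl)oxy]pent-2-enoate | COC(=O)/C(CB1OC(C)(C)C(C)(C)O1)=C/[C@H](O[Si](CC)(CC)CC)C[C@@]2(C)OC(/C(C)=C\CO[Si](CC)(CC)CC)=CC2=O
F6 | step 9 | methyl (2E,4R)-5-{(2R)-2-methyl-3-oxo-5-[(2Z)-4-oxobut-2-en-2-yl]-2,3-dihydrofuran-2-yl}-2-[(4,4,5,5-tetramethyl-1,3,2-dioxaborolan-2-yl)methyl]-4-[(triethylsilyl)oxy]pent-2-enoate | COC(=O)/C(CB1OC(C)(C)C(C)(C)O1)=C/[C@H](O[Si](CC)(CC)CC)C[C@@]2(C)OC(/C(C)=C\C=O)=CC2=O
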